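**Strategy.** The ring is a carvone-type 2-methylcyclohex-2-enone in disguise. Its six carbons split into the C(CH3)=CH–CH2 half (methyl-bearing carbon, future epoxide CH, ring CH2) and the O=C–CH(O)–CH half (ring carbonyl, acyloxy carbon, side-chain carbon). A one-flask [3+3] annulation joins them: the lithium dianion of a β-hydroxy ketone carrying the full side chain is C-allylated by (Z)-1-bromo-3-iodobut-2-ene, and iodine–lithium exchange then sends the alkenyllithium into the neighbouring ester. The allylation makes the CH2–CH ring bond, the acylation the carbonyl–C(CH3) ring bond. Methylenation, two acylations, Luche reduction, hydroxyl-directed epoxidation and reoxidation complete the target.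

Key step: step 7

Assumption: 1, 4 and 8 (as toluene solution, cracked to the monomer before use) are bought; all other reagents are standard commercial chemicals.

Step 1
Reactants: 1 but-2-yn-1-ol
Product: 2 (2Z)-3-iodobut-2-en-1-ol
Conditions: NaAlH2(OCH2CH2OCH3)2 (Red-Al), THF, 0 °C to rt; then I2, −78 °C
Reagents that add atoms: iodine, II
Why: Alkoxide-directed trans-hydroalumination of the propargylic alcohol puts aluminium on C3, and iodinolysis with retention should give the Z-iodoalkene (hydroalumination–iodination).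

Step 2
Reactants: 2 (2Z)-3-iodobut-2-en-1-ol
Product: 3 (2Z)-1-bromo-3-iodobut-2-ene
Conditions: CBr4, PPh3, CH2Cl2, 0 °C
Reagents that add atoms: carbon tetrabromide, BrC(Br)(Br)Br
Why: Appel bromination of the primary allylic alcohol is neutral and should leave the alkene geometry and the C–I bond untouched.

Step 3
Reactants: 4 6-methylhept-5-en-2-one (used in excess)
Product: 5 (3R)-6-methyl-3-[(phenylamino)oxy]hept-5-en-2-one
Conditions: PhNO (slow addition), L-proline (20 mol %), DMSO, rt
Reagents that add atoms: nitrosobenzene, O=Nc1ccccc1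
Why: Proline-catalysed α-aminoxylation (O-selective nitroso aldol) runs through the more substituted enamine, and the carboxylic acid of L-proline directs PhN=O to one enamine face, which should set the (3R) centre.

Step 4
Reactants: 5 (3R)-6-methyl-3-[(phenylamino)oxy]hept-5-en-2-one
Product: 6 (3R)-3-hydroxy-6-methylhept-5-en-2-one
Conditions: Zn dust, AcOH–THF–H2O, 0 °C to rt
Reagents that add atoms: none
Why: Reductive N–O cleavage frees the ketol without touching the stereocentre or the alkene.

Step 5
Reactants: 6 (3R)-3-hydroxy-6-methylhept-5-en-2-one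
Product: 7 (3R)-3-[(tert-butyldimethylsilyl)oxy]-6-methylhept-5-en-2-one
Conditions: TBSCl, imidazole, DMF, 0 °C to rt
Reagents that add atoms: tert-butyldimethylsilyl chloride, CC(C)(C)[Si](C)(C)Cl
Why: Standard silylation of the secondary alcohol; the bulky silyl ether later disfavours enolisation toward the oxygenated carbon.

Step 6
Reactants: 7 (3R)-3-[(tert-butyldimethylsilyl)oxy]-6-methylhept-5-en-2-one; 8 ethyl glyoxylate
Product: 9 ethyl (2S,5R)-5-[(tert-butyldimethylsilyl)oxy]-2-hydroxy-8-methyl-4-oxonon-7-enoate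
Conditions: D-proline (30 mol %), DMSO–CHCl3, 4 °C
Reagents that add atoms: none
Why: Enamine-catalysed direct aldol addition: the enamine forms on the unhindered methyl side, and the Houk–List transition state of D-proline should deliver the (2S) carbinol.

Step 7
Reactants: 9 ethyl (2S,5R)-5-[(tert-butyldimethylsilyl)oxy]-2-hydroxy-8-methyl-4-oxonon-7-enoate; 3 (2Z)-1-bromo-3-iodobut-2-ene
Product: 11 (5R,6S)-5-[(2R)-2-[(tert-butyldimethylsilyl)oxy]-5-methylhex-4-enoyl]-6-hydroxy-2-methylcyclohex-2-en-1-one, via C3-allylated hydroxy keto ester 10 (not isolated)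
Conditions: LiN(i-Pr)2 (2.2 equiv), THF, −78 °C; 3, −78 to −30 °C; LiN(i-Pr)2 (1.1 equiv), −78 °C; t-BuLi (5.5 equiv), −78 °C; AcOH quench at −78 °C
Reagents that add atoms: none
Why: The alkoxide–enolate dianion of 9 is C-allylated at the primary allylic bromide of 3 (SN2, Fráter–Seebach-type alkylation of a lithium-chelated β-oxido enolate) to give 10; the extra LiN(i-Pr)2 turns the side-chain ketone of 10 back into its enolate, and iodine–lithium exchange then generates a (Z)-alkenyllithium that attacks the only electrophile left, the ethyl ester, in an acyl substitution that closes the cyclohexenone. The closest known reaction types are the anti-selective dianion alkylation of β-hydroxy carbonyl compounds and the halogen–metal-exchange-initiated intramolecular acylation of (Z)-iodoalkenyl esters (Parham/Cooke-type cyclisation). The single ring is closed in the 6-exo-trig mode by the second bond, and the Z-iodoalkene becomes the endocyclic C2=C3 bond. The new stereocentre C5 is first set anti to the carbinol by the chelated enolate, is erased by the protective re-enolisation and is re-formed on protonation, where it should settle trans to the C6 hydroxyl (both equatorial) because it stays epimerisable beside the ketone; C6 and the silyloxy carbon are carried through from 9. The selectivity needed is ester over ketone toward the alkenyllithium and exchange over carbonyl addition by t-BuLi: the first is secured by holding the ketone as its enolate, the second by the speed of iodine–lithium exchange at −78 °C, the excess t-BuLi only re-lithiating the liberated amine. The lithium alkoxide next to the ester chelates the tetrahedral intermediate, so the enone should be set free only on quench.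

Step 8
Reactants: 11 (5R,6S)-5-[(2R)-2-[(tert-butyldimethylsilyl)oxy]-5-methylhex-4-enoyl]-6-hydroxy-2-methylcyclohex-2-en-1-one (used crude)
Product: 12 (5S,6S)-5-[(3R)-3-[(tert-butyldimethylsilyl)oxy]-6-methylhepta-1,5-dien-2-yl]-6-hydroxy-2-methylcyclohex-2-en-1-one
Conditions: Ph3PCH3Br, KN(SiMe3)2, THF, 0 °C; then 11, −78 to 0 °C (3 equiv ylide)
Reagents that add atoms: methyltriphenylphosphonium bromide, C[P+](c1ccccc1)(c1ccccc1)c1ccccc1.[Br-]
Why: Wittig methylenation; the first equivalent of ylide deprotonates the hydroxyl, and the resulting α-oxido group should deactivate the conjugated ring carbonyl so that the saturated side-chain ketone reacts, while reversible enolisation lets C5 settle trans before it is fixed.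

Step 9
Reactants: 12 (5S,6S)-5-[(3R)-3-[(tert-butyldimethylsilyl)oxy]-6-methylhepta-1,5-dien-2-yl]-6-hydroxy-2-methylcyclohex-2-en-1-one
Product: 13 (1S,6S)-6-[(3R)-3-[(tert-butyldimethylsilyl)oxy]-6-methylhepta-1,5-dien-2-yl]-3-methyl-2-oxocyclohex-3-en-1-yl 3-methylbut-2-enoate
Conditions: 3-methylbut-2-enoic acid, DCC, DMAP (cat.), CH2Cl2, 0 °C to rt
Reagents that add atoms: 3-methylbut-2-enoic acid, CC(C)=CC(=O)O
Why: Steglich esterification of the α-hydroxy enone avoids the acid chloride/amine conditions that deconjugate senecioates through a vinylketene.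

Step 10
Reactants: 13 (1S,6S)-6-[(3R)-3-[(tert-butyldimethylsilyl)oxy]-6-methylhepta-1,5-dien-2-yl]-3-methyl-2-oxocyclohex-3-en-1-yl 3-methylbut-2-enoate
Product: 14 (1S,6S)-6-[(3R)-3-hydroxy-6-methylhepta-1,5-dien-2-yl]-3-methyl-2-oxocyclohex-3-en-1-yl 3-methylbut-2-enoate
Conditions: HF·pyridine, THF–pyridine, 0 °C to rt
Reagents that add atoms: none
Why: Buffered fluoride desilylation should spare the α-acyloxy enone and the dienes; it is done before the epoxide exists.

Step 11
Reactants: 14 (1S,6S)-6-[(3R)-3-hydroxy-6-methylhepta-1,5-dien-2-yl]-3-methyl-2-oxocyclohex-3-en-1-yl 3-methylbut-2-enoate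
Product: 15 (1S,6S)-6-[(3R)-3-(acetyloxy)-6-methylhepta-1,5-dien-2-yl]-3-methyl-2-oxocyclohex-3-en-1-yl 3-methylbut-2-enoate
Conditions: Ac2O, pyridine, DMAP (cat.), CH2Cl2, 0 °C
Reagents that add atoms: acetic anhydride, CC(=O)OC(C)=O
Why: Routine acetylation of the allylic secondary alcohol, the only free hydroxyl.

Step 12
Reactants: 15 (1S,6S)-6-[(3R)-3-(acetyloxy)-6-methylhepta-1,5-dien-2-yl]-3-methyl-2-oxocyclohex-3-en-1-yl 3-methylbut-2-enoate
Product: 16 (1S,2S,6S)-6-[(3R)-3-(acetyloxy)-6-methylhepta-1,5-dien-2-yl]-2-hydroxy-3-methylcyclohex-3-en-1-yl 3-methylbut-2-enoate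
Conditions: NaBH4, CeCl3·7H2O, MeOH, −78 °C
Reagents that add atoms: none
Why: Luche 1,2-reduction; axial hydride delivery on the half-chair with both substituents equatorial should give the equatorial alcohol, trans to the acyloxy group and cis to the side chain (as carvone gives cis-carveol).

Step 13
Reactants: 16 (1S,2S,6S)-6-[(3R)-3-(acetyloxy)-6-methylhepta-1,5-dien-2-yl]-2-hydroxy-3-methylcyclohex-3-en-1-yl 3-methylbut-2-enoate
Product: 17 (1R,2R,3S,4S,6S)-4-[(3R)-3-(acetyloxy)-6-methylhepta-1,5-dien-2-yl]-2-hydroxy-1-methyl-7-oxabicyclo[4.1.0]heptan-3-yl 3-methylbut-2-enoate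
Conditions: VO(acac)2 (5 mol %), t-BuOOH, CH2Cl2, 0 °C
Reagents that add atoms: tert-butyl hydroperoxide, CC(C)(C)OO
Why: Hydroxyl-directed epoxidation delivers oxygen syn to the allylic alcohol, which places the epoxide cis to the side chain (the face that direct nucleophilic epoxidation of the enone would not give); the other alkenes are not allylic alcohols.

Step 14
Reactants: 17 (1R,2R,3S,4S,6S)-4-[(3R)-3-(acetyloxy)-6-methylhepta-1,5-dien-2-yl]-2-hydroxy-1-methyl-7-oxabicyclo[4.1.0]heptan-3-yl 3-methylbut-2-enoate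
Product: 18 (1S,3S,4S,6S)-4-[(3R)-3-(acetyloxy)-6-methylhepta-1,5-dien-2-yl]-1-methyl-2-oxo-7-oxabicyclo[4.1.0]heptan-3-yl 3-methylbut-2-enoate
Conditions: Dess–Martin periodinane, NaHCO3, CH2Cl2, 0 °C to rt
Reagents that add atoms: none
Why: Buffered Dess–Martin oxidation turns the epoxy alcohol into the epoxy ketone without opening the epoxide or epimerising the α-acyloxy carbon.

**Compound list**

1 | but-2-yn-1-ol | CC#CCO | starting material
2 | (2Z)-3-iodobut-2-en-1-ol | OC/C=C(/C)I | intermediate
3 | (2Z)-1-bromo-3-iodobut-2-ene | BrC/C=C(/C)I | intermediate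
4 | 6-methylhept-5-en-2-one | CC(=O)CCC=C(C)C | starting material
5 | (3R)-6-methyl-3-[(phenylamino)oxy]hept-5-en-2-one | CC(=O)[C@@H](CC=C(C)C)ONc1ccccc1 | intermediate
6 | (3R)-3-hydroxy-6-methylhept-5-en-2-one | CC(=O)[C@@H](CC=C(C)C)O | intermediate
7 | (3R)-3-[(tert-butyldimethylsilyl)oxy]-6-methylhept-5-en-2-one | CC(=O)[C@@H](CC=C(C)C)O[Si](C)(C)C(C)(C)C | intermediate
8 | ethyl glyoxylate (ethyl oxoacetate) | CCOC(=O)C=O | starting material
9 | ethyl (2S,5R)-5-[(tert-butyldimethylsilyl)oxy]-2-hydroxy-8-methyl-4-oxonon-7-enoate | CCOC(=O)[C@@H](O)CC(=O)[C@@H](CC=C(C)C)O[Si](C)(C)C(C)(C)C | intermediate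
10 | ethyl (2S,3R,5R)-5-[(tert-butyldimethylsilyl)oxy]-2-hydroxy-3-[(2Z)-3-iodobut-2-en-1-yl]-8-methyl-4-oxonon-7-enoate (formed in the flask in step 7) | CCOC(=O)[C@@H](O)[C@@H](C/C=C(/C)I)C(=O)[C@@H](CC=C(C)C)O[Si](C)(C)C(C)(C)C | intermediate
11 | (5R,6S)-5-[(2R)-2-[(tert-butyldimethylsilyl)oxy]-5-methylhex-4-enoyl]-6-hydroxy-2-methylcyclohex-2-en-1-one | O=C([C@@H](CC=C(C)C)O[Si](C)(C)C(C)(C)C)[C@@H]1CC=C(C)C(=O)[C@H]1O | intermediate
12 | (5S,6S)-5-[(3R)-3-[(tert-butyldimethylsilyl)oxy]-6-methylhepta-1,5-dien-2-yl]-6-hydroxy-2-methylcyclohex-2-en-1-one | C=C([C@@H](CC=C(C)C)O[Si](C)(C)C(C)(C)C)[C@@H]1CC=C(C)C(=O)[C@H]1O | intermediate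
13 | (1S,6S)-6-[(3R)-3-[(tert-butyldimethylsilyl)oxy]-6-methylhepta-1,5-dien-2-yl]-3-methyl-2-oxocyclohex-3-en-1-yl 3-methylbut-2-enoate | C=C([C@@H](CC=C(C)C)O[Si](C)(C)C(C)(C)C)[C@@H]1CC=C(C)C(=O)[C@H]1OC(=O)C=C(C)C | intermediate
14 | (1S,6S)-6-[(3R)-3-hydroxy-6-methylhepta-1,5-dien-2-yl]-3-methyl-2-oxocyclohex-3-en-1-yl 3-methylbut-2-enoate | C=C([C@@H](CC=C(C)C)O)[C@@H]1CC=C(C)C(=O)[C@H]1OC(=O)C=C(C)C | intermediate
15 | (1S,6S)-6-[(3R)-3-(acetyloxy)-6-methylhepta-1,5-dien-2-yl]-3-methyl-2-oxocyclohex-3-en-1-yl 3-methylbut-2-enoate | C=C([C@@H](CC=C(C)C)OC(C)=O)[C@@H]1CC=C(C)C(=O)[C@H]1OC(=O)C=C(C)C | intermediate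
16 | (1S,2S,6S)-6-[(3R)-3-(acetyloxy)-6-methylhepta-1,5-dien-2-yl]-2-hydroxy-3-methylcyclohex-3-en-1-yl 3-methylbut-2-enoate (hydroxyl cis to the side chain, trans to the ester) | C=C([C@@H](CC=C(C)C)OC(C)=O)[C@@H]1CC=C(C)[C@H](O)[C@H]1OC(=O)C=C(C)C | intermediate
17 | (1R,2R,3S,4S,6S)-4-[(3R)-3-(acetyloxy)-6-methylhepta-1,5-dien-2-yl]-2-hydroxy-1-methyl-7-oxabicyclo[4.1.0]heptan-3-yl 3-methylbut-2-enoate (epoxide cis to hydroxyl and side chain) | C=C([C@@H](CC=C(C)C)OC(C)=O)[C@@H]1C[C@@H]2O[C@]2(C)[C@H](O)[C@H]1OC(=O)C=C(C)C | intermediate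
18 | (1S,3S,4S,6S)-4-[(3R)-3-(acetyloxy)-6-methylhepta-1,5-dien-2-yl]-1-methyl-2-oxo-7-oxabicyclo[4.1.0]heptan-3-yl 3-methylbut-2-enoate (CNP0168401.1) | C=C([C@@H](CC=C(C)C)OC(C)=O)[C@@H]1C[C@@H]2O[C@]2(C)C(=O)[C@H]1OC(=O)C=C(C)C | target

**Totals.** 14 steps in all. The longest linear sequence is 12 steps (4 to 18, steps 3–14); steps 1–2 make the three-carbon partner 3.

**Steps most likely to fail**

Step 7 (key step). Several processes may go wrong in the one-flask sequence. The alkenyllithium may be protonated by liberated amine before it cyclises. It may attack the side-chain carbonyl in a five-membered closure if re-enolisation is incomplete. Excess t-BuLi may add to the enone if the tetrahedral intermediate collapses early. The β-hydroxy ketone product may lose water toward an aromatic acylphenol on work-up, and the configuration next to the ketone may not settle cleanly. The fallback sets out from 9 and 3 and comes back at 12. The sequence is stopped after the dianion allylation (LiN(i-Pr)2, 2.2 equiv) and 10 is isolated. Its ketone is methylenated under non-basic Takai–Lombardo conditions (Zn, CH2Br2, TiCl4, THF–CH2Cl2) to ethyl (2S,3S,5R)-5-[(tert-butyldimethylsilyl)oxy]-2-hydroxy-3-[(2Z)-3-iodobut-2-en-1-yl]-8-methyl-4-methylidenenon-7-enoate F1, in which the allylation-derived stereocentre is no longer epimerisable. Iodine–lithium exchange with t-BuLi (3.2 equiv, THF, −78 °C) then closes the ring by intramolecular acylation on the ester, now the only carbonyl group, and gives 12 directly, so that step 8 is not needed.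

Step 8. The ylide may attack the conjugated ring carbonyl as well, and its basicity may trigger retro-aldol opening, dehydration toward the phenol or epimerisation at the silyloxy carbon. The fallback sets out from 11 and comes back at 12 by a Peterson olefination. The weakly basic organocerium reagent from Me3SiCH2Li and CeCl3 (THF, −78 °C) is added to the saturated ketone to give the β-hydroxysilane (5R,6S)-5-[(3R)-3-[(tert-butyldimethylsilyl)oxy]-2-hydroxy-6-methyl-1-(trimethylsilyl)hept-5-en-2-yl]-6-hydroxy-2-methylcyclohex-2-en-1-one F2 (both epimers at the new carbinol carbon). Elimination with KH in THF at 0 °C then gives 12.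

Step 6. Enamine formation on the hindered α-silyloxy methyl ketone may be slow, and facial selectivity may be poor because catalyst control has to work against the existing silyloxy stereocentre. The fallback sets out from 7 and 8 and comes back at 9. The kinetic lithium enolate of 7 (LiN(i-Pr)2, THF, −78 °C) is added to 8; this should give 9 together with its C2 epimer, ethyl (2R,5R)-5-[(tert-butyldimethylsilyl)oxy]-2-hydroxy-8-methyl-4-oxonon-7-enoate F3. Because the silyloxy centre is fixed, the two are diastereomers and are separated by chromatography.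

**Further compounds**

F1 | step 7 | ethyl (2S,3S,5R)-5-[(tert-butyldimethylsilyl)oxy]-2-hydroxy-3-[(2Z)-3-iodobut-2-en-1-yl]-8-methyl-4-methylidenenon-7-enoate | CCOC(=O)[C@@H](O)[C@@H](C/C=C(/C)I)C(=C)[C@@H](CC=C(C)C)O[Si](C)(C)C(C)(C)C
F2 | step 8 | (5R,6S)-5-[(3R)-3-[(tert-butyldimethylsilyl)oxy]-2-hydroxy-6-methyl-1-(trimethylsilyl)hept-5-en-2-yl]-6-hydroxy-2-methylcyclohex-2-en-1-one (epimers at the new carbinol carbon) | C[Si](C)(C)CC(O)([C@@H](CC=C(C)C)O[Si](C)(C)C(C)(C)C)[C@@H]1CC=C(C)C(=O)[C@H]1O
F3 | step 6 | ethyl (2R,5R)-5-[(tert-butyldimethylsilyl)oxy]-2-hydroxy-8-methyl-4-oxonon-7-enoate | CCOC(=O)[C@H](O)CC(=O)[C@@H](CC=C(C)C)O[Si](C)(C)C(C)(C)C
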